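## Retrosynthetic overview

- Last bond: C6–C7 (prostanoid numbering), made by a stereoretentive Stille coupling of a ring (Z)-enol triflate with an (E)-vinylstannane that carries the (S)-carbinol. This fixes 5E and 7Z and needs no protecting groups.
- The (Z)-enol triflate comes from (S)-2-bromo-4-hydroxy-4-(octadienyl)cyclopentenone by α-formylation and chelation-controlled O-triflation.
- The only ring made in the route (the furan is bought) is the cyclopentenone, formed by an enantioselective oxa-Piancatelli rearrangement of a 3-bromo-5-alkylfurfuryl alcohol. Water adds to furan C5, which creates the tertiary C–O bond.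
- The furan comes from 3-bromofuran-2-carbaldehyde and (2Z,5Z)-1-bromoocta-2,5-diene (1-bromopent-2-yne + propargyl alcohol, then semihydrogenation).
- The stannane comes from methyl 4-chloro-4-oxobutanoate and (E)-1,2-bis(tributylstannyl)ethene, followed by Corey–Bakshi–Shibata reduction.

Assumption: the (R)-configured phosphoramide catalyst of step 6 gives the (S)-enone 11; if the sense of induction is opposite, its enantiomer is used.

## Route

Step 1
Reactants: 1 1-bromopent-2-yne; 2 prop-2-yn-1-ol
Product: 3 octa-2,5-diyn-1-ol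
Conditions: CuI, NaI, K2CO3, DMF, 23 °C
Reagents that add atoms: none
Why: Copper-mediated coupling of a terminal alkyne with a propargylic bromide (copper acetylide substitution) gives the skipped diyne and tolerates the free alcohol.

Step 2
Reactants: 3 octa-2,5-diyn-1-ol
Product: 4 (2Z,5Z)-octa-2,5-dien-1-ol
Conditions: H2 (1 atm), Pd/CaCO3 poisoned with Pb(OAc)2, quinoline, MeOH, 0–23 °C
Reagents that add atoms: none
Why: Lindlar semihydrogenation adds H2 syn to each alkyne and stops at the alkene, so both double bonds are Z.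

Step 3
Reactants: 4 (2Z,5Z)-octa-2,5-dien-1-ol
Product: 5 (2Z,5Z)-1-bromoocta-2,5-diene
Conditions: CBr4, PPh3, CH2Cl2, 0 °C
Reagents that add atoms: carbon tetrabromide, BrC(Br)(Br)Br
Why: The Appel reaction converts the primary allylic alcohol to the bromide by SN2 at 0 °C without moving or isomerising the Z alkenes.

Step 4
Reactants: 6 3-bromofuran-2-carbaldehyde
Product: 7 (3-bromofuran-2-yl)methanol
Conditions: NaBH4, MeOH, 0 °C
Reagents that add atoms: none
Why: Borohydride reduction of the aldehyde leaves the furyl bromide untouched.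

Step 5
Reactants: 7 (3-bromofuran-2-yl)methanol; 5 (2Z,5Z)-1-bromoocta-2,5-diene
Product: 9 [3-bromo-5-[(2Z,5Z)-octa-2,5-dien-1-yl]furan-2-yl]methanol, via dilithiated furylmethanolate 8 (not isolated)
Conditions: LiN(iPr)2 (2.2 equiv), THF, −78 → −40 °C; then 5, −78 → 0 °C; aqueous work-up
Reagents that add atoms: none
Why: After O-deprotonation the amide base removes the only remaining furan α-proton (C5), and the furyllithium displaces the primary allylic bromide by SN2 (furan metalation–alkylation) with both Z alkenes retained.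

Step 6
Reactants: 9 [3-bromo-5-[(2Z,5Z)-octa-2,5-dien-1-yl]furan-2-yl]methanol
Product: 11 (4S)-2-bromo-4-hydroxy-4-[(2Z,5Z)-octa-2,5-dien-1-yl]cyclopent-2-en-1-one, via dihydrofuranol hemiketal 10 (not isolated)
Conditions: (R)-N-triflylphosphoramide of 3,3′-bis(2,4,6-triisopropylphenyl)-1,1′-bi-2-naphthol (5 mol %), H2O (5 equiv), toluene, 0 → 23 °C
Reagents that add atoms: water, O
Why: Proposed new method: a catalytic enantioselective oxa-Piancatelli rearrangement of a primary 5-alkylfurfuryl alcohol that creates a tetrasubstituted carbinol. The strong chiral Brønsted acid ionises the alcohol (the 5-alkyl group and the bromine lone pair stabilise the furfuryl/oxocarbenium cation), water adds at furan C5 to form the new C–O bond (hemiketal 10), and ring opening gives the 1,4-dihydroxypentadienyl cation, which stays ion-paired with the chiral phosphoramide anion. Conrotatory 4π-electrocyclisation between the exocyclic CH2 and the former C5 closes the ring, and its torquoselectivity sets the (S)-carbinol. Because the carbinol carbon has no hydrogen, no dehydration or isomerisation can follow. The closest known reactions are chiral phosphoric acid catalysed aza-Piancatelli rearrangements, chiral Brønsted acid catalysed Nazarov cyclisations and the racemic oxa-Piancatelli rearrangement of 5-methylfurfuryl alcohols.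

Step 7
Reactants: 11 (4S)-2-bromo-4-hydroxy-4-[(2Z,5Z)-octa-2,5-dien-1-yl]cyclopent-2-en-1-one
Product: 13 (4R,5Z)-2-bromo-4-hydroxy-5-(hydroxymethylidene)-4-[(2Z,5Z)-octa-2,5-dien-1-yl]cyclopent-2-en-1-one, via dilithium dienolate alkoxide 12 (not isolated)
Conditions: LiN(SiMe3)2 (2.2 equiv), THF, −78 °C; HCO2CH2CF3, −78 °C; buffered aqueous work-up
Reagents that add atoms: 2,2,2-trifluoroethyl formate, O=COCC(F)(F)F
Why: Crossed Claisen condensation (α-formylation) at C5, the only enolisable position, gives the hydrogen-bonded Z-hydroxymethylene enol. The alkoxide cannot be eliminated and the carbinol centre is untouched (the descriptor changes only through CIP priorities).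

Step 8
Reactants: 13 (4R,5Z)-2-bromo-4-hydroxy-5-(hydroxymethylidene)-4-[(2Z,5Z)-octa-2,5-dien-1-yl]cyclopent-2-en-1-one
Product: 15 (Z)-[(5R)-3-bromo-5-hydroxy-5-[(2Z,5Z)-octa-2,5-dien-1-yl]-2-oxocyclopent-3-en-1-ylidene]methyl trifluoromethanesulfonate, via lithium chelate enolate 14 (not isolated)
Conditions: LiN(SiMe3)2 (1.0 equiv), THF, −78 °C; N-(5-chloropyridin-2-yl)bis(trifluoromethanesulfonyl)imide, −78 → −30 °C; aqueous work-up
Reagents that add atoms: N-(5-chloropyridin-2-yl)bis(trifluoromethanesulfonyl)imide, O=S(=O)(N(c1ccc(Cl)cn1)S(=O)(=O)C(F)(F)F)C(F)(F)F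
Why: One equivalent of base deprotonates only the acidic enol. Lithium bridges the enolate and ring-carbonyl oxygens, so O-sulfonylation (enol triflate formation) freezes the Z geometry, with the triflate syn to C=O and away from the quaternary carbinol.

Step 9
Reactants: 16 methyl 4-chloro-4-oxobutanoate; 17 (E)-1,2-bis(tributylstannyl)ethene
Product: 18 methyl (5E)-4-oxo-6-(tributylstannyl)hex-5-enoate
Conditions: Pd(PPh3)4 (3 mol %), 17 (1.5 equiv), toluene, 60 °C
Reagents that add atoms: none
Why: Stille acylation (Migita–Kosugi–Stille coupling of an acid chloride) replaces one tin with retention of E geometry; the remaining C–Sn bond is deactivated by the new acyl group, so mono-acylation prevails.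

Step 10
Reactants: 18 methyl (5E)-4-oxo-6-(tributylstannyl)hex-5-enoate
Product: 19 methyl (4S,5E)-4-hydroxy-6-(tributylstannyl)hex-5-enoate
Conditions: (R)-1-methyl-3,3-diphenyltetrahydro-1H,3H-pyrrolo[1,2-c][1,3,2]oxazaborole (20 mol %), catecholborane, toluene, −78 °C; then MeOH, pH 7 buffer
Reagents that add atoms: none
Why: Corey–Bakshi–Shibata reduction with the stannylvinyl group as the large substituent gives the (S)-allylic alcohol from the (R)-catalyst. The ester and vinylstannane are inert at −78 °C, and the neutral work-up avoids lactonisation.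

Step 11
Reactants: 15 (Z)-[(5R)-3-bromo-5-hydroxy-5-[(2Z,5Z)-octa-2,5-dien-1-yl]-2-oxocyclopent-3-en-1-ylidene]methyl trifluoromethanesulfonate; 19 methyl (4S,5E)-4-hydroxy-6-(tributylstannyl)hex-5-enoate
Product: 20 methyl (4S,5E,7Z)-7-[(5R)-3-bromo-5-hydroxy-5-[(2Z,5Z)-octa-2,5-dien-1-yl]-2-oxocyclopent-3-en-1-ylidene]-4-hydroxyhept-5-enoate
Conditions: Pd2(dba)3 (2.5 mol %), AsPh3 (20 mol %), CuI (10 mol %), N-methylpyrrolidone, 23 °C
Reagents that add atoms: none
Why: Migita–Kosugi–Stille coupling proceeds with retention at both sp2 carbons, so Z-triflate plus E-stannane give the 5E,7Z dienone. Oxidative addition into the vinylogous acyl triflate at room temperature is much faster than into the α-bromoenone C–Br bond, and both free hydroxyls are tolerated.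

## Compound list

1 | 1-bromopent-2-yne | CCC#CCBr | starting material
2 | prop-2-yn-1-ol | C#CCO | starting material
3 | octa-2,5-diyn-1-ol | CCC#CCC#CCO | intermediate
4 | (2Z,5Z)-octa-2,5-dien-1-ol | CC/C=C\C/C=C\CO | intermediate
5 | (2Z,5Z)-1-bromoocta-2,5-diene | CC/C=C\C/C=C\CBr | intermediate
6 | 3-bromofuran-2-carbaldehyde | O=Cc1occc1Br | starting material
7 | (3-bromofuran-2-yl)methanol | OCc1occc1Br | intermediate
8 | lithium (3-bromo-5-lithiofuran-2-yl)methanolate | [Li]OCc1oc([Li])cc1Br | intermediate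
9 | [3-bromo-5-[(2Z,5Z)-octa-2,5-dien-1-yl]furan-2-yl]methanol | CC/C=C\C/C=C\Cc1cc(Br)c(CO)o1 | intermediate
10 | 4-bromo-5-methylidene-2-[(2Z,5Z)-octa-2,5-dien-1-yl]-2,5-dihydrofuran-2-ol | CC/C=C\C/C=C\CC1(O)C=C(Br)C(=C)O1 | intermediate
11 | (4S)-2-bromo-4-hydroxy-4-[(2Z,5Z)-octa-2,5-dien-1-yl]cyclopent-2-en-1-one | CC/C=C\C/C=C\C[C@@]1(O)C=C(Br)C(=O)C1 | intermediate
12 | dilithium salt (alkoxide and cross-conjugated enolate) of 11 | CC/C=C\C/C=C\C[C@@]1(O[Li])C=C(Br)C(O[Li])=C1 | intermediate
13 | (4R,5Z)-2-bromo-4-hydroxy-5-(hydroxymethylidene)-4-[(2Z,5Z)-octa-2,5-dien-1-yl]cyclopent-2-en-1-one | CC/C=C\C/C=C\C[C@@]1(O)C=C(Br)C(=O)/C1=C\O | intermediate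
14 | lithium (Z)-enolate of 13 | CC/C=C\C/C=C\C[C@@]1(O)C=C(Br)C(=O)/C1=C\O[Li] | intermediate
15 | (Z)-[(5R)-3-bromo-5-hydroxy-5-[(2Z,5Z)-octa-2,5-dien-1-yl]-2-oxocyclopent-3-en-1-ylidene]methyl trifluoromethanesulfonate | CC/C=C\C/C=C\C[C@@]1(O)C=C(Br)C(=O)/C1=C\OS(=O)(=O)C(F)(F)F | intermediate
16 | methyl 4-chloro-4-oxobutanoate | COC(=O)CCC(Cl)=O | starting material
17 | (E)-1,2-bis(tributylstannyl)ethene | CCCC[Sn](CCCC)(CCCC)/C=C/[Sn](CCCC)(CCCC)CCCC | starting material
18 | methyl (5E)-4-oxo-6-(tributylstannyl)hex-5-enoate | CCCC[Sn](CCCC)(CCCC)/C=C/C(=O)CCC(=O)OC | intermediate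
19 | methyl (4S,5E)-4-hydroxy-6-(tributylstannyl)hex-5-enoate | CCCC[Sn](CCCC)(CCCC)/C=C/[C@@H](O)CCC(=O)OC | intermediate
20 | methyl (4S,5E,7Z)-7-[(5R)-3-bromo-5-hydroxy-5-[(2Z,5Z)-octa-2,5-dien-1-yl]-2-oxocyclopent-3-en-1-ylidene]-4-hydroxyhept-5-enoate | CC/C=C\C/C=C\C[C@@]1(O)C=C(Br)C(=O)/C1=C\C=C\[C@@H](O)CCC(=O)OC | target

## Step count and risks

Total step count: 11. Longest linear sequence: 8 steps (1 → 3 → 4 → 5 → 9 → 11 → 13 → 15 → 20, i.e. steps 1, 2, 3, 5, 6, 7, 8, 11).

The three steps most likely to fail: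

**Step 6 (the proposed new rearrangement).** Ionisation of a primary furfuryl alcohol may be slow, the open-chain ketone intermediate could tautomerise or pull the β,γ-alkene into conjugation, and the level and sense of induction are untested. Fallback, from 9 back to 11 by known chemistry: 9 is rearranged without chiral control under established oxa-Piancatelli conditions (ZnCl2, aqueous dioxane, 80 °C) to give racemic 2-bromo-4-hydroxy-4-[(2Z,5Z)-octa-2,5-dien-1-yl]cyclopent-2-en-1-one F3. Its enantiomers are separated by preparative chromatography on a chiral stationary phase (amylose tris(3,5-dimethylphenylcarbamate), supercritical CO2/MeOH) to deliver 11.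

**Step 5 (second metalation of the bromofuran).** Deprotonation at C5 of the lithium alkoxide may be sluggish, and a 5-lithio-3-bromofuran can undergo bromine migration. Fallback, from 5 back to 9: commercial 2,4-dibromofuran undergoes selective bromine–lithium exchange at the α-position (n-BuLi, Et2O, −78 °C) and is alkylated with 5 to give 4-bromo-2-[(2Z,5Z)-octa-2,5-dien-1-yl]furan F1. LiN(iPr)2 then removes the α-proton next to bromine (lithium is already ortho to Br, so no migration is possible), and DMF gives 3-bromo-5-[(2Z,5Z)-octa-2,5-dien-1-yl]furan-2-carbaldehyde F2. NaBH4 in MeOH reduces F2 to 9.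

**Step 8 (geometry and lability of the enol triflate).** If chelation control is incomplete, the E-triflate forms as well, and the vinylogous acyl triflate is sensitive to nucleophiles. Fallback, from 13 back to 20: 13 is triflated without geometric control (Et3N, same triflimide, CH2Cl2) to a mixture of 15 and (E)-[(5R)-3-bromo-5-hydroxy-5-[(2Z,5Z)-octa-2,5-dien-1-yl]-2-oxocyclopent-3-en-1-ylidene]methyl trifluoromethanesulfonate F4. The mixture is coupled with 19 as in step 11, and 20 is separated by HPLC from methyl (4S,5E,7E)-7-[(5R)-3-bromo-5-hydroxy-5-[(2Z,5Z)-octa-2,5-dien-1-yl]-2-oxocyclopent-3-en-1-ylidene]-4-hydroxyhept-5-enoate F5. F5 is irradiated (benzene, Pyrex-filtered light) to a photostationary 7E/7Z mixture, as is known for this class of cross-conjugated alkylidene cyclopentenones, and recycled to give more 20.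

## Further compounds

F1 | step 5 | 4-bromo-2-[(2Z,5Z)-octa-2,5-dien-1-yl]furan | CC/C=C\C/C=C\Cc1cc(Br)co1
F2 | step 5 | 3-bromo-5-[(2Z,5Z)-octa-2,5-dien-1-yl]furan-2-carbaldehyde | CC/C=C\C/C=C\Cc1cc(Br)c(C=O)o1
F3 | step 6 | racemic 2-bromo-4-hydroxy-4-[(2Z,5Z)-octa-2,5-dien-1-yl]cyclopent-2-en-1-one | CC/C=C\C/C=C\CC1(O)C=C(Br)C(=O)C1
F4 | step 8 | (E)-[(5R)-3-bromo-5-hydroxy-5-[(2Z,5Z)-octa-2,5-dien-1-yl]-2-oxocyclopent-3-en-1-ylidene]methyl trifluoromethanesulfonate | CC/C=C\C/C=C\C[C@@]1(O)C=C(Br)C(=O)/C1=C/OS(=O)(=O)C(F)(F)F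
F5 | step 8 | methyl (4S,5E,7E)-7-[(5R)-3-bromo-5-hydroxy-5-[(2Z,5Z)-octa-2,5-dien-1-yl]-2-oxocyclopent-3-en-1-ylidene]-4-hydroxyhept-5-enoate | CC/C=C\C/C=C\C[C@@]1(O)C=C(Br)C(=O)/C1=C/C=C/[C@@H](O)CCC(=O)OC
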